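Read the plateau of the delta flask first: the quick number stands there, and the options turn on what stopped it.

common to all: free catalyst 20 mM

|  | starting material | second substrate | reagent | temperature | remark | time |
|---|---|---|---|---|---|---|
| delta | 0.40 M | 0.20 M | 0.48 M | 50 °C | the very flask that is asked about, followed so far |  |
| alpha | 0.20 M | 0.20 M | 0.48 M | 45 °C | run made earlier |  |
| flask | 0.40 M | 0.200 M | 0.480 M | 50 °C |  | 25 h |

delta run (percent of the starting material charged)

| time / h | target / % | starting material / % |
|---|---|---|
| 4.00 | 56 | 42 |
| 8.00 | 62 | 32 |
| 10.0 | 66 | 32 |
| 15.0 | 64 | 30 |
| 20.0 | 62 | 31 |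
| 25.0 | 62 | 31 |

alpha run (percent of the starting material charged)

| time / min | target / % | starting material / % |
|---|---|---|
| 15.0 | 10 | 92 |
| 30.0 | 15 | 84 |
| 50.0 | 21 | 77 |
| 60.0 | 26 | 76 |
| 80.0 | 30 | 67 |
| 90.0 | 33 | 65 |
| 120 | 43 | 59 |

(scatter of a reading: 1.5 percentage points)

- west: at 25 h take out 90% of the target then present, then wait 2.0 d
- south-east: at 25 h raise the temperature by 15 K, then wait 2.0 d
- east: at 25 h add free catalyst, 50.0% of the amount charged, then wait 2.0 d
- north-west: change nothing and wait 2.0 d more
- south-west: at 25 h add reagent, 50.0% of the amount charged, then wait 2.0 d

- target that was removed still counts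
- candidate steps: starting material + free catalyst <-> catalyst intermediate A; reagent + catalyst intermediate A -> free catalyst + target; second substrate + free catalyst <-> catalyst intermediate B; reagent + catalyst intermediate B -> free catalyst + second product; catalyst intermediate B + target -> spent catalyst
- additions bring no volume worth counting

- target, in percent of the starting material first charged, at 25 h
- the option that brings most further target ("none" if no option brings more than 2 percentage points) (west / south-east / east / north-west / south-west / none)
- target present, with what was taken out counted in, in percent of the starting material first charged, after south-east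
- target present, with what was taken out counted in, in percent of the starting material first charged, after east

The last three delta readings average 62.7% target and 30.7% starting material, so that target is the reckoned answer for now, and starting material is still present while the readings stay flat. The two leave a deficit of 6.67%, a reading about one scatter of 1.5 percentage points from the 5.00% that one catalyst charge would lock as spent catalyst, one target each. So on that deficit of 6.67% the catalyst of the delta flask reads as dead, and the useful measure is the turnover number N, target ever made per catalyst charged, locked target counted:

N = (plateau target + catalyst charge) / catalyst charge = 13.5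

The last candidate step forms spent catalyst from catalyst intermediate B and target, so on that step the loss per turnover grows with target present. With the other concentrations held fixed, catalyst lost then goes as the square of target made, M. In logarithms, lg M rises 0.5 per decade of catalyst and, if intermediate B follows second substrate, falls 0.5 per decade of it. For the east addition:

lg(M′/M) = 0.5 × lg(30.0 mM / 20 mM) = 0.0880

Γ, turnovers per added catalyst = 6.08

Each added catalyst locks one target, so clearing the margin of 2 points needs Γ above 1.80, and the reckoned Γ is larger than that. My reckoning therefore chooses east, with target near 75.4%. The rule holds starting material fixed, while the delta flask reads 30.7% of it, so I take that figure as a high estimate. With the catalyst read as dead, my reckoning leaves south-east at the plateau.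

The forecast gives 63% for now, 63% after south-east, 64.5% after east, and best none, expecting “a net gain of about 1.5 points”, under the margin. On east, my reckoning and the forecast part.

The simulation gives 63.3% for now, 63.3% after south-east, 69.7% after east, and best east.

    starting material + free catalyst ⇌ catalyst intermediate A (K = 3.80 M⁻¹, k = 0.0120 M⁻¹ s⁻¹, Ea = 76.0 kJ mol⁻¹, ΔH = 13.0 kJ mol⁻¹)
    reagent + catalyst intermediate A → free catalyst + target (k = 0.0480 M⁻¹ s⁻¹, Ea = 45.0 kJ mol⁻¹)
    second substrate + free catalyst ⇌ catalyst intermediate B (K = 23.0 M⁻¹, k = 0.00580 M⁻¹ s⁻¹, Ea = 52.0 kJ mol⁻¹, ΔH = 5.00 kJ mol⁻¹)
    reagent + catalyst intermediate B → free catalyst + second product (k = 0.00240 M⁻¹ s⁻¹, Ea = 53.0 kJ mol⁻¹)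
    catalyst intermediate B + target → spent catalyst (k = 0.00120 M⁻¹ s⁻¹, Ea = 68.0 kJ mol⁻¹)
    (constants at 50 °C)

East returned Γ = 3.57, above the 1.80 needed and below the 6.08 reckoned. A neighbouring flask charged with 0.12 M of second substrate gets from the same rule lg(N′/N) = 0.5 × lg(0.200 M / 0.12 M) = 0.111, so N′ = 17.5. That neighbouring flask stands at 75.7% target at 25 h, which is N′ = 16.1.

All runs stem from a simulated flask for an exercise, noise included.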